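**Retrosynthetic overview** (ring A = dioxygenated benzo ring, B = furan, C = central six-membered dienone, D = butenolide)
1. Target 15 ← tri-O-methyl ether 14 by global O-demethylation in the last step.
2. Ring C is closed last: CO is inserted between benzofuran C2–H and the benzylidene C–H of the (Z)-5-benzylidene butenolide 13 (new oxidative double C–H carbonylation, forming both C–C bonds of the ring C ketone).
3. 13 ← vinylogous aldol condensation of the 3,4-diaryl butenolide 9 with benzaldehyde; 9 ← two site-selective Suzuki couplings on 3,4-dibromofuran-2(5H)-one (ring D, bought), first at C4 and then at C3.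
4. Boronate 5 (rings A and B) ← benzofuran-3-yl triflate 4 ← coumaranone 3 ← 2'-hydroxy-4',5'-dimethoxyacetophenone 1.
5. Ring order: A (bought) → B → D attached (bought) → C.

Assumption: the target has no stereocentre and no stereogenic double bond, so the achiral structure as drawn is the single species to be made; the only stereo-element in the route is the Z alkene of 13.

**Step 1**
Reactants: 1 1-(2-hydroxy-4,5-dimethoxyphenyl)ethan-1-one
Product: 2 2-bromo-1-(2-hydroxy-4,5-dimethoxyphenyl)ethan-1-one
Conditions: CuBr2 (2.1 equiv), EtOAc/CHCl3 (1:1), reflux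
Reagents that add atoms: copper dibromide, Br[Cu]Br
Why: CuBr2 brominates the enol of an aryl methyl ketone selectively at the α-carbon (ketone α-bromination), leaving the chelated phenol and the ring untouched; no stereocentre is formed.

**Step 2**
Reactants: 2 2-bromo-1-(2-hydroxy-4,5-dimethoxyphenyl)ethan-1-one
Product: 3 5,6-dimethoxy-1-benzofuran-3(2H)-one
Conditions: NaOAc (3 equiv), EtOH, reflux
Reagents that add atoms: none
Why: Intramolecular Williamson etherification (5-exo-tet SN2 of the phenoxide on the α-bromoketone) is the standard closure to benzofuran-3(2H)-ones.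

**Step 3**
Reactants: 3 5,6-dimethoxy-1-benzofuran-3(2H)-one
Product: 4 5,6-dimethoxy-1-benzofuran-3-yl trifluoromethanesulfonate
Conditions: Tf2O (1.2 equiv), iPr2NEt (1.5 equiv), CH2Cl2, −78 → 0 °C
Reagents that add atoms: trifluoromethanesulfonic anhydride, O=S(=O)(OS(=O)(=O)C(F)(F)F)C(F)(F)F
Why: Enol triflate formation is driven by aromatisation of the coumaranone enol to the benzofuran, so O-sulfonylation is clean.

**Step 4**
Reactants: 4 5,6-dimethoxy-1-benzofuran-3-yl trifluoromethanesulfonate
Product: 5 2-(5,6-dimethoxy-1-benzofuran-3-yl)-4,4,5,5-tetramethyl-1,3,2-dioxaborolane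
Conditions: B2pin2 (1.2 equiv), PdCl2(dppf) (3 mol %), KOAc (3 equiv), 1,4-dioxane, 80 °C
Reagents that add atoms: bis(pinacolato)diboron, CC1(C)OB(OC1(C)C)B1OC(C)(C)C(C)(C)O1
Why: Miyaura borylation of a heteroaryl triflate (oxidative addition, acetate-assisted transmetalation with the diboron, reductive elimination) is routine and tolerates the methyl ethers.

**Step 5**
Reactants: 5 2-(5,6-dimethoxy-1-benzofuran-3-yl)-4,4,5,5-tetramethyl-1,3,2-dioxaborolane; 6 3,4-dibromofuran-2(5H)-one
Product: 7 3-bromo-4-(5,6-dimethoxy-1-benzofuran-3-yl)furan-2(5H)-one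
Conditions: PdCl2(MeCN)2 (5 mol %), AsPh3 (20 mol %), Ag2O (3 equiv), THF/H2O (20:1), 65 °C
Reagents that add atoms: none
Why: Suzuki–Miyaura coupling in which oxidative addition occurs selectively at the C4–Br bond (the β-position of the enoate, a vinylogous acyl bromide), while the near-neutral Ag2O activation spares the base-sensitive butenolide and the C3–Br bond.

**Step 6**
Reactants: 7 3-bromo-4-(5,6-dimethoxy-1-benzofuran-3-yl)furan-2(5H)-one; 8 (4-methoxyphenyl)boronic acid
Product: 9 4-(5,6-dimethoxy-1-benzofuran-3-yl)-3-(4-methoxyphenyl)furan-2(5H)-one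
Conditions: Pd(OAc)2 (5 mol %), SPhos (10 mol %), K3PO4 (2 equiv), toluene/H2O (10:1), 80 °C
Reagents that add atoms: none
Why: A second Suzuki–Miyaura coupling at the remaining α-bromo enoate position, with a bulky electron-rich biarylphosphine to overcome the hindrance next to the C4 aryl group.

**Step 7**
Reactants: 9 4-(5,6-dimethoxy-1-benzofuran-3-yl)-3-(4-methoxyphenyl)furan-2(5H)-one; 10 benzaldehyde
Product: 13 (5Z)-5-benzylidene-4-(5,6-dimethoxy-1-benzofuran-3-yl)-3-(4-methoxyphenyl)furan-2(5H)-one, via silyloxyfuran 11 (not isolated), via silyl aldol adduct 12 (not isolated)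
Conditions: TBSOTf (1.3 equiv), iPr2NEt (3 equiv), CH2Cl2, 0 °C → rt; then DBU (2 equiv), rt
Reagents that add atoms: tert-butyldimethylsilyl trifluoromethanesulfonate, CC(C)(C)[Si](C)(C)OS(=O)(=O)C(F)(F)F (its silyl group is carried by 11 and 12 only)
Why: Vinylogous Mukaiyama aldol addition of the 2-silyloxyfuran formed in the flask, followed by DBU-promoted E1cB elimination, gives the thermodynamic Z alkene (phenyl syn to the ring oxygen, away from the C4 aryl group), which is the geometry needed for ring closure.

**Step 8**
Reactants: 13 (5Z)-5-benzylidene-4-(5,6-dimethoxy-1-benzofuran-3-yl)-3-(4-methoxyphenyl)furan-2(5H)-one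
Product: 14 tri-O-methyl ether of the target (dibenzofuran-4(1H)-one core in dibenzofuran numbering: phenyl on C3, γ-lactone fused across C1–C2 with the lactone O on C2 and C1 doubly bonded to the lactone carbon that carries the 4-methoxyphenyl group and the lactone C=O, OMe on C7 and C8)
Conditions: Pd(OAc)2 (10 mol %), Cu(OAc)2 (3 equiv), PivOH (1 equiv), CO (1 atm), 4 Å MS, 1,4-dioxane, 100 °C
Reagents that add atoms: carbon monoxide, [C-]#[O+]
Why: Proposed new method: a palladium-catalysed dehydrogenative carbonylative annulation that joins a heteroaryl C–H and an alkenyl C–H through CO, in which pivalate-assisted concerted metalation–deprotonation at the benzofuran C2–H (its most acidic C–H, further acidified by the butenolide acceptor on C3) gives a heteroaryl complex of divalent palladium, CO insertion gives an aroyl–palladium species that the Z geometry holds next to the benzylidene C–H, and ring C then closes either by vinylic C–H metalation and C–C reductive elimination from a seven-membered acyl(alkenyl)palladacycle or by 6-endo acylpalladation of the enol-lactone C=C (acyl to the benzylic carbon, positive character taken up by the lactone oxygen) followed by acetate-assisted loss of the hydrogen that is now α to the new ketone, while Cu(OAc)2 returns zerovalent palladium to divalent palladium; the competing 5-exo insertion gives a palladium alkyl without a β-hydrogen and should revert, the fully conjugated 14 is the thermodynamic sink, and no stereocentre is formed; the closest known reaction type is the palladium-catalysed oxidative double C–H carbonylation of diaryl ethers to xanthones and of biaryls to fluorenones (together with carbonylative Heck cyclisation).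

**Step 9**
Reactants: 14 tri-O-methyl ether of the target
Product: 15 CNP0139113.0 (the same pentacycle with OH on C7 and C8 and a 4-hydroxyphenyl group on the lactone carbon; achiral)
Conditions: BBr3 (6 equiv), CH2Cl2, −78 °C → rt; then H2O, 0 °C
Reagents that add atoms: none
Why: Lewis acid ether cleavage (BBr3 complexation of each aryl methyl ether and SN2 attack of bromide on methyl) frees the three phenols, while the enol lactone and dienone are not attacked at low temperature; there is no stereocentre to scramble.

**Compound list**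
1 | 1-(2-hydroxy-4,5-dimethoxyphenyl)ethan-1-one (2'-hydroxy-4',5'-dimethoxyacetophenone) | COc1cc(O)c(cc1OC)C(C)=O | starting material
2 | 2-bromo-1-(2-hydroxy-4,5-dimethoxyphenyl)ethan-1-one | COc1cc(O)c(cc1OC)C(=O)CBr | intermediate
3 | 5,6-dimethoxy-1-benzofuran-3(2H)-one | COc1cc2OCC(=O)c2cc1OC | intermediate
4 | 5,6-dimethoxy-1-benzofuran-3-yl trifluoromethanesulfonate | COc1cc2occ(OS(=O)(=O)C(F)(F)F)c2cc1OC | intermediate
5 | 2-(5,6-dimethoxy-1-benzofuran-3-yl)-4,4,5,5-tetramethyl-1,3,2-dioxaborolane | COc1cc2occ(B3OC(C)(C)C(C)(C)O3)c2cc1OC | intermediate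
6 | 3,4-dibromofuran-2(5H)-one | O=C1OCC(Br)=C1Br | starting material
7 | 3-bromo-4-(5,6-dimethoxy-1-benzofuran-3-yl)furan-2(5H)-one | O=C1OCC(c2coc3cc(OC)c(OC)cc23)=C1Br | intermediate
8 | (4-methoxyphenyl)boronic acid | COc1ccc(cc1)B(O)O | starting material
9 | 4-(5,6-dimethoxy-1-benzofuran-3-yl)-3-(4-methoxyphenyl)furan-2(5H)-one | O=C1OCC(c2coc3cc(OC)c(OC)cc23)=C1c1ccc(OC)cc1 | intermediate
10 | benzaldehyde | O=Cc1ccccc1 | starting material
11 | tert-butyl{[4-(5,6-dimethoxy-1-benzofuran-3-yl)-3-(4-methoxyphenyl)furan-2-yl]oxy}dimethylsilane | CC(C)(C)[Si](C)(C)Oc1occ(-c2coc3cc(OC)c(OC)cc23)c1-c1ccc(OC)cc1 | intermediate (not isolated)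
12 | 5-{[(tert-butyldimethylsilyl)oxy](phenyl)methyl}-4-(5,6-dimethoxy-1-benzofuran-3-yl)-3-(4-methoxyphenyl)furan-2(5H)-one (racemic mixture of diastereomers; both centres are lost in the elimination) | O=C1OC(C(O[Si](C)(C)C(C)(C)C)c2ccccc2)C(c2coc3cc(OC)c(OC)cc23)=C1c1ccc(OC)cc1 | intermediate (not isolated)
13 | (5Z)-5-benzylidene-4-(5,6-dimethoxy-1-benzofuran-3-yl)-3-(4-methoxyphenyl)furan-2(5H)-one | O=C1O/C(=C\c2ccccc2)C(c2coc3cc(OC)c(OC)cc23)=C1c1ccc(OC)cc1 | intermediate
14 | tri-O-methyl ether of the target (pentacyclic dienone lactone with 7,8-dimethoxy groups and a 4-methoxyphenyl group; no stereocentre) | O=C1OC2=C(c3ccccc3)C(=O)c3oc4cc(OC)c(OC)cc4c3C2=C1c1ccc(OC)cc1 | intermediate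
15 | CNP0139113.0 (pentacyclic dienone lactone with 7,8-dihydroxy groups, a 3-phenyl group and a 4-hydroxyphenyl group on the lactone carbon; no stereocentre) | O=C1OC2=C(c3ccccc3)C(=O)c3oc4cc(O)c(O)cc4c3C2=C1c1ccc(O)cc1 | target

**Total step count:** 9. **Longest linear sequence:** 9 steps (1 → 15); 6, 8 and 10 enter as bought building blocks.

**Steps most likely to fail**

Step 8 (the new carbonylative closure of ring C). The risks are reduction of divalent palladium by CO before C–H palladation and simple carboxylation of benzofuran C2 without ring closure. The fallback uses known chemistry, sets out from 9 and comes back at 14. Butenolide 9 is put through the vinylogous Mukaiyama aldol protocol of step 7, but with tert-butyl benzoylformate (TBSOTf, iPr2NEt, CH2Cl2), to give the silyl aldol adduct F1. DBU converts this by E1cB elimination into the (E)-alkylidene tert-butyl ester F2, in which the carboxyl group is syn to the benzofuranyl group; any Z isomer is equilibrated with catalytic iodine and light. TFA in CH2Cl2 cleaves the ester to the carboxylic acid F3. TFAA then closes ring C by intramolecular Friedel–Crafts acylation at benzofuran C2 through the mixed anhydride, giving 14.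

Step 5 (site-selective first coupling on the dibromobutenolide with a heteroaryl boronate). The risks are bis-coupling, protodeboronation and base damage to 6. The fallback sets out from 5 and comes back at 9. Tandem transesterification–Dieckmann condensation of methyl (4-methoxyphenyl)acetate with methyl glycolate (KOtBu, DMF) gives 3-(4-methoxyphenyl)tetronic acid F4. TsCl and Et3N give its enol tosylate F5. A single Suzuki–Miyaura coupling of F5 with boronate 5 (PdCl2(PPh3)2, KF, THF/H2O, 60 °C) gives 9 directly, so no choice between two C–Br bonds arises and steps 5 and 6 are both replaced.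

Step 9 (BBr3 on the finished pentacycle). The risks are lactone opening and decomposition of the catechol-bearing dienone under strong Lewis acid. The fallback sets out from 13 and comes back at 15. BBr3 is used instead on the simple benzylidene butenolide 13 to give the triphenol F6. Ac2O and pyridine give the triacetate F7. The carbonylative annulation of step 8 is run on F7 to give the target triacetate F8. The acetates are then removed with 1 M HCl in THF at 45 °C to give 15, so the pentacycle never meets BBr3.

**Further compounds**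
F1 | step 8 | tert-butyl 2-[(tert-butyldimethylsilyl)oxy]-2-[3-(5,6-dimethoxy-1-benzofuran-3-yl)-4-(4-methoxyphenyl)-5-oxo-2,5-dihydrofuran-2-yl]-2-phenylacetate (mixture of diastereomers) | CC(C)(C)OC(=O)C(O[Si](C)(C)C(C)(C)C)(c1ccccc1)C1OC(=O)C(c2ccc(OC)cc2)=C1c1coc2cc(OC)c(OC)cc12
F2 | step 8 | tert-butyl (2E)-2-[3-(5,6-dimethoxy-1-benzofuran-3-yl)-4-(4-methoxyphenyl)-5-oxofuran-2(5H)-ylidene]-2-phenylacetate | O=C1O/C(=C(\c2ccccc2)C(=O)OC(C)(C)C)C(c2coc3cc(OC)c(OC)cc23)=C1c1ccc(OC)cc1
F3 | step 8 | (2E)-2-[3-(5,6-dimethoxy-1-benzofuran-3-yl)-4-(4-methoxyphenyl)-5-oxofuran-2(5H)-ylidene]-2-phenylacetic acid | O=C1O/C(=C(\c2ccccc2)C(=O)O)C(c2coc3cc(OC)c(OC)cc23)=C1c1ccc(OC)cc1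
F4 | step 5 | 4-hydroxy-3-(4-methoxyphenyl)furan-2(5H)-one | O=C1OCC(O)=C1c1ccc(OC)cc1
F5 | step 5 | 4-(4-methoxyphenyl)-5-oxo-2,5-dihydrofuran-3-yl 4-methylbenzenesulfonate | O=C1OCC(OS(=O)(=O)c2ccc(C)cc2)=C1c1ccc(OC)cc1
F6 | step 9 | (5Z)-5-benzylidene-4-(5,6-dihydroxy-1-benzofuran-3-yl)-3-(4-hydroxyphenyl)furan-2(5H)-one | O=C1O/C(=C\c2ccccc2)C(c2coc3cc(O)c(O)cc23)=C1c1ccc(O)cc1
F7 | step 9 | triacetate of F6 (acetoxy groups on benzofuran C5 and C6 and on the para position of the C3 aryl group) | O=C1O/C(=C\c2ccccc2)C(c2coc3cc(OC(C)=O)c(OC(C)=O)cc23)=C1c1ccc(OC(C)=O)cc1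
F8 | step 9 | triacetate of 15 (acetoxy groups on C7 and C8 and on the para position of the aryl group on the lactone carbon) | O=C1OC2=C(c3ccccc3)C(=O)c3oc4cc(OC(C)=O)c(OC(C)=O)cc4c3C2=C1c1ccc(OC(C)=O)cc1
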